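## The problem

The target is a bibenzyl built on a 2,2-dimethyl-2H-chromene. Its benzene ring (ring A) has no hydrogen left and carries six different substituents in a fixed order: O1 on C8a, the pyran carbon on C4a, the 4-hydroxyphenethyl chain on C5, the methyl ester on C6, a free phenol on C7 and a prenyl group on C8. There is no stereocentre, so the problem is one of regiochemistry and functional-group tolerance. The two isoprenoid C5 units sit on the two carbons (C8 and C4a) ortho to the same oxygen, one open and one closed into the pyran. A plan that adds both to a finished resorcinol must therefore tell two electronically similar positions apart and also beat O-alkylation. The sensitive groups set narrow limits. A prenyl group ortho to a free phenol closes to a chroman with acid and is attacked by halogens and quinone oxidants. The two alkenes exclude hydrogenation, the salicylate ester excludes hot hydroxide, and the two free phenols exclude methyl or benzyl ethers as protecting groups. The feature that makes the key step possible is the oxygen pattern of ring A: the oxygens on C7 and C8a are meta to each other and the ester carbon C6 is ortho to C7. This is the pattern of a folded poly-β-carbonyl chain, in which C7 and C8a are carbonyl carbons, C6, C8 and C4a are their α-carbons, and C5 is a carbonyl carbon that has lost its oxygen. Ring A can therefore be cut into a malonate (C6, its ester, C7) and a conjugated ynone (C8, C8a, C4a, C5, with both side chains already attached), and formed from them by two polar C–C bond formations at the phenol oxidation level, with no oxidant.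

## Retrosynthesis

**Target 14 to resorcylate 11 and 3-methylbut-2-enal 12.** The cut is through O1–C2 and C4–C4a of the pyran ring, a formal [3+3] chromene annulation. In 11 (benzoate numbering: C1 ester, C2 OH, C3 prenyl, C4 OH, C5 H, C6 phenethyl) only C5 is unsubstituted, so the position of the chromene is fixed by default. Cutting only the O–C bond, through a propargyl ether, would instead need a selective O-alkylation among three phenols. Removing the C8 prenyl group first would leave an arene prenylation to compete with the chromene. Compound 11 has one ring fewer and the second C5 unit comes from a bulk enal. The forward reaction must form a C–C bond at a ring carbon flanked by the phenethyl chain and must leave the side-chain phenol alone.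

**Resorcylate 11 to ynone 7 and dimethyl malonate 8 (key disconnection).** The cut is through C1–C6 and C2–C3 of the benzoate ring. Malonate 8 supplies C1, C2 and the ester; ynone 7 supplies C3 to C6, with the prenyl group already on the α′-methylene (future C3) and the phenethyl chain on the alkyne terminus (future C6). Against prenylation of a preformed arene, this sets the prenyl position by connectivity, and the resorcinol oxygens never need protection. The same annulation one oxidation level lower (alkene in place of alkyne) is better known, but it would end in a dehydrogenation next to a prenyl group; it is kept as the fallback. The precursor 7 is an open chain with two functional groups. The forward reaction needs conjugate addition at the alkyne carbon bearing the phenethyl chain, then C-acylation (not O-acylation) of an ester by the methylene that carries the prenyl group.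

**Ynone 7 to silyl alkyne 6 and Weinreb amide 3.** The cut is the carbonyl–alkyne bond. Acylation of an acetylide fixes which alkyne carbon is β to the carbonyl, which the key step depends on. A route through a 1,3-diketone would not control this, and a propargylic alcohol would cost an oxidation step. The forward reaction must stop at mono-acylation, and the phenol must be masked for this step only.

**Alkyne 6 to phenol 5 to aldehyde 4; amide 3 to acetamide 1 and prenyl bromide 2.** Alkyne 6 is the silyl ether of 5, and the alkyne carbon of 5 comes from a one-carbon homologation of aldehyde 4. Amide 3 is cut at the Cα–CH2 bond, so the prenyl unit enters intact from bromide 2. Both cuts lead to simple purchasable compounds.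

## Roads not taken

**Alternative 1:** (the most obvious) Cut the C8–prenyl bond and the pyran ring of a finished bibenzyl, methyl 2,4-dihydroxy-6-[2-(4-hydroxyphenyl)ethyl]benzoate A1. The forward key step is electrophilic C-prenylation of A1 at C3, followed by chromene formation at C5. In A1 both C3 and C5 are activated and both oxygens can be alkylated, so the step that decides the identity of the product has no control element. A1 itself needs masked phenols while the two rings are joined, which adds protecting-group steps. The chosen plan fixes the prenyl position through the connectivity of 7.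

**Alternative 2:** (biosynthesis-like end-game) Cut only the O1–C2 bond, leading back to the 3,5-diprenyl resorcylate A2. The forward key step is oxidative cyclisation of the C5 prenyl group onto O4, by a quinone dehydrogenation through an ortho-quinone methide. In A2 two prenyl groups flank the same phenol and the C3 prenyl group also neighbours the 2-OH, so three chromenes can form and nothing in the substrate prefers one. The oxidant also threatens the para-hydroxybenzylic position of the side chain, and A2 needs two regioselective arene prenylations. The chosen plan brings the two C5 units in at different times and oxidation levels: one as a saturated ketone chain, one as an enal.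

**Alternative 3:** (cycloaddition) Cut C1–C2 and C5–C6 of the benzoate ring: Diels–Alder reaction of bis-silyloxy diene A3 (from methyl 2-prenylacetoacetate) with ynoate A4, then loss of methanol, to reach 11 after desilylation. This also builds the ring around the prenyl group. However, A3 is a tetrasubstituted, moisture-sensitive ketene acetal that needs two silylations, and A4 is a β-alkyl ynoate and a poor dienophile, so forcing thermal conditions are expected. The chosen ionic annulation uses the same polarity with bench-stable partners 7 and 8 and sodium methoxide.

Key step: step 5

Remark: the SMILES holds no stereocentre and no stereodefined open-chain alkene; aldehyde 4 is taken as a catalogue compound.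

## Route

Step 1
Reactants: 1 N-methoxy-N-methylacetamide; 2 1-bromo-3-methylbut-2-ene (prenyl bromide)
Product: 3 N-methoxy-N,5-dimethylhex-4-enamide
Conditions: LiN(i-Pr)2 (1.05 equiv), THF, −78 °C; then 2, −78 → −20 °C
Reagents that add atoms: none
Why: Alkylation of the lithium enolate of a Weinreb acetamide with a primary allylic bromide (SN2); the enolate is kept at −78 °C to suppress self-acylation, and attack at the unhindered CH2 of 2 gives the linear prenyl chain.

Step 2
Reactants: 4 3-(4-hydroxyphenyl)propanal
Product: 5 4-(but-3-yn-1-yl)phenol
Conditions: dimethyl (1-diazo-2-oxopropyl)phosphonate, K2CO3, MeOH, 0 °C → rt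
Reagents that add atoms: dimethyl (1-diazo-2-oxopropyl)phosphonate (Ohira–Bestmann reagent), CC(=O)C(=[N+]=[N-])P(=O)(OC)OC
Why: Ohira–Bestmann (Seyferth–Gilbert) homologation: the diazomethylphosphonate anion freed by methanolysis adds to the aldehyde, and loss of dimethyl phosphate and N2 with a 1,2-hydride shift gives the terminal alkyne; the phenoxide is a spectator.

Step 3
Reactants: 5 4-(but-3-yn-1-yl)phenol
Product: 6 tert-butyl[4-(but-3-yn-1-yl)phenoxy]dimethylsilane
Conditions: TBSCl, imidazole, DMF, rt
Reagents that add atoms: tert-butyldimethylsilyl chloride, CC(C)(C)[Si](C)(C)Cl
Why: Standard silylation of a phenol; the silyl ether is needed only so that the phenol does not quench the acetylide in step 4, and it is meant to be lost again in step 5.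

Step 4
Reactants: 6 tert-butyl[4-(but-3-yn-1-yl)phenoxy]dimethylsilane; 3 N-methoxy-N,5-dimethylhex-4-enamide
Product: 7 1-{4-[(tert-butyldimethylsilyl)oxy]phenyl}-9-methyldec-8-en-3-yn-5-one
Conditions: n-BuLi (1.05 equiv), THF, −78 °C; then 3, −78 → 0 °C; AcOH quench at −78 °C
Reagents that add atoms: none
Why: Acylation of a lithium acetylide with a Weinreb amide; the chelated tetrahedral intermediate survives until the quench, so the ynone is not attacked again, and the acidic quench keeps the liberated hydroxylamine from adding to the ynone.

Step 5
Reactants: 7 1-{4-[(tert-butyldimethylsilyl)oxy]phenyl}-9-methyldec-8-en-3-yn-5-one; 8 dimethyl malonate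
Product: 11 methyl 2,4-dihydroxy-6-[2-(4-hydroxyphenyl)ethyl]-3-(3-methylbut-2-en-1-yl)benzoate, via silyl Michael adduct 9 (not isolated), via phenol Michael adduct 10 (not isolated)
Conditions: 8, NaH, THF, 0 °C → rt; then NaOMe, MeOH, 65 °C; cold 1 M HCl to pH 4
Reagents that add atoms: none
Why: In the first stage sodium dimethyl malonate adds to the β-carbon of ynone 7 (C3, the alkyne carbon bearing the phenethyl chain) while the phenol is still silylated, so no phenoxide competes for the ynone; this gives the delocalised anion of 9, whose C3=C4 geometry equilibrates freely. In NaOMe/MeOH the aryl silyl ether is methanolysed (10) and the α′-methylene C6, the carbon that carries the prenyl group, attacks one malonate ester in a Claisen condensation; the cyclohexenedione so formed is a tautomer of the resorcylate and aromatises at once, so no oxidant is needed. The closest known reaction types are the condensation of sodio-malonic esters with alkyl alkynyl ketones to resorcylic esters and the Michael–Claisen annulation of malonate with enones to dihydroresorcylates. The one ring closed is the benzene ring, by a 6-(enolexo)-exo-trig acylation that makes the C2–C3 bond of the benzoate; the C1–C6 bond is made before it, intermolecularly. No stereocentre is formed. Three selectivities are needed: conjugate addition at C3 and not at the carbonyl (soft malonate anion, polarised ynone); C-acylation and not O-acylation (O-acylation would give a 2-pyranone, but methoxide reopens that lactone whereas the resorcylate phenoxide cannot go back, so the mixture should drain to 11); and attack by C6 and not by another α-carbon (only C6 reaches an ester through a six-membered transition state). The prenyl alkene and the remaining ester are spectators under methoxide, and the prenyl group ends up on ring C3 between the two oxygens because of the connectivity of 7, not through any selective substitution of an arene.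

Step 6
Reactants: 11 methyl 2,4-dihydroxy-6-[2-(4-hydroxyphenyl)ethyl]-3-(3-methylbut-2-en-1-yl)benzoate; 12 3-methylbut-2-enal
Product: 14 methyl 7-hydroxy-5-[2-(4-hydroxyphenyl)ethyl]-2,2-dimethyl-8-(3-methylbut-2-en-1-yl)-2H-chromene-6-carboxylate (CNP0133674.0), via ortho-quinone methide 13 (not isolated)
Conditions: ethylenediammonium diacetate (20 mol %), toluene, 110 °C
Reagents that add atoms: none
Why: Formal [3+3] chromene annulation: amine-catalysed condensation of the enal at the only unsubstituted ring carbon (C5, ortho to the free 4-OH and para to the 2-OH) gives ortho-quinone methide 13, which closes by oxa-6π electrocyclisation onto the 4-oxygen. C3 is blocked by the prenyl group and the 2-OH is held in the hydrogen bond to the ester, so no other chromene can form; the para-alkylphenol of the side chain is not nucleophilic enough to react under these conditions.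

## Compound list

1 | N-methoxy-N-methylacetamide | CC(=O)N(C)OC | starting material
2 | 1-bromo-3-methylbut-2-ene (prenyl bromide) | CC(C)=CCBr | starting material
3 | N-methoxy-N,5-dimethylhex-4-enamide | CC(C)=CCCC(=O)N(C)OC | intermediate
4 | 3-(4-hydroxyphenyl)propanal | O=CCCc1ccc(O)cc1 | starting material
5 | 4-(but-3-yn-1-yl)phenol | C#CCCc1ccc(O)cc1 | intermediate
6 | tert-butyl[4-(but-3-yn-1-yl)phenoxy]dimethylsilane | C#CCCc1ccc(O[Si](C)(C)C(C)(C)C)cc1 | intermediate
7 | 1-{4-[(tert-butyldimethylsilyl)oxy]phenyl}-9-methyldec-8-en-3-yn-5-one | CC(C)=CCCC(=O)C#CCCc1ccc(O[Si](C)(C)C(C)(C)C)cc1 | intermediate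
8 | dimethyl malonate (dimethyl propanedioate) | COC(=O)CC(=O)OC | starting material
9 | dimethyl 2-[(3Z)-1-{4-[(tert-butyldimethylsilyl)oxy]phenyl}-9-methyl-5-oxodeca-3,8-dien-3-yl]propanedioate (silyl Michael adduct; formed and consumed in step 5; the cyclising Z isomer is shown, E and Z interconvert through the anion) | COC(=O)C(C(=O)OC)/C(CCc1ccc(O[Si](C)(C)C(C)(C)C)cc1)=C\C(=O)CCC=C(C)C | intermediate
10 | dimethyl 2-[(3Z)-1-(4-hydroxyphenyl)-9-methyl-5-oxodeca-3,8-dien-3-yl]propanedioate (phenol Michael adduct; formed and consumed in step 5) | COC(=O)C(C(=O)OC)/C(CCc1ccc(O)cc1)=C\C(=O)CCC=C(C)C | intermediate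
11 | methyl 2,4-dihydroxy-6-[2-(4-hydroxyphenyl)ethyl]-3-(3-methylbut-2-en-1-yl)benzoate | COC(=O)c1c(O)c(CC=C(C)C)c(O)cc1CCc1ccc(O)cc1 | intermediate
12 | 3-methylbut-2-enal | CC(C)=CC=O | starting material
13 | methyl 2-hydroxy-6-[2-(4-hydroxyphenyl)ethyl]-3-(3-methylbut-2-en-1-yl)-5-[(Z)-3-methylbut-2-en-1-ylidene]-4-oxocyclohexa-1(6),2-diene-1-carboxylate (ortho-quinone methide; formed and consumed in step 6) | COC(=O)C1=C(CCc2ccc(O)cc2)/C(=C/C=C(C)C)C(=O)C(CC=C(C)C)=C1O | intermediate
14 | methyl 7-hydroxy-5-[2-(4-hydroxyphenyl)ethyl]-2,2-dimethyl-8-(3-methylbut-2-en-1-yl)-2H-chromene-6-carboxylate (CNP0133674.0) | COC(=O)c1c(O)c(CC=C(C)C)c2c(c1CCc1ccc(O)cc1)C=CC(C)(C)O2 | target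

## Step count and risk

Total step count: 6. Longest linear sequence: 5 (steps 2, 3, 4, 5, 6 from aldehyde 4); step 1 is a one-step side branch.

**Step 5 (key step).** The ring closure may go through oxygen instead of carbon and stall at the lactone stage if the 2-pyranone is not reopened fast enough. Base-induced alkyne-to-allene isomerisation of the ynone before conjugate addition is a second risk. The fallback moves one oxidation level down, where O-closure gives only a labile enol lactone and the Michael–Claisen annulation is the textbook process, and pays for it with a separate dehydrogenation that uses no halogen or quinone. It sets out from 7. Semi-hydrogenation (H2, Pd/CaCO3 poisoned with Pb(OAc)2, quinoline, EtOAc) should give (3Z)-1-{4-[(tert-butyldimethylsilyl)oxy]phenyl}-9-methyldeca-3,8-dien-5-one F1. Treatment of F1 with 8 and NaOMe in MeOH at reflux should give, with loss of the silyl group, the trans dihydroresorcylate methyl (1RS,6SR)-4-hydroxy-6-[2-(4-hydroxyphenyl)ethyl]-3-(3-methylbut-2-en-1-yl)-2-oxocyclohex-3-ene-1-carboxylate F2. Its trianion (LiN(i-Pr)2, 3.3 equiv, THF, −78 °C) should take up PhSeBr at C1, the last-formed and most reactive carbanion, to give the selenide methyl 4-hydroxy-6-[2-(4-hydroxyphenyl)ethyl]-3-(3-methylbut-2-en-1-yl)-2-oxo-1-(phenylselanyl)cyclohex-3-ene-1-carboxylate F3, with the selanyl group trans to the side chain and so syn to the C6 hydrogen. Oxidation (H2O2, pyridine, CH2Cl2, 0 °C) and selenoxide syn-elimination towards C6 give a dienone that tautomerises to the arene. The fallback comes back to the route at 11.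

**Step 6.** C–C bond formation at C5 may be slow, because this carbon lies between the 4-OH and the phenethyl chain, and the enal may then be lost to self-condensation. The fallback replaces the intermolecular condensation by an intramolecular sigmatropic shift. It sets out from 11. The most acidic phenol, the 4-OH para to the ester, is alkylated with 3-chloro-3-methylbut-1-yne (K2CO3, 1.1 equiv, KI, catalytic CuI, acetone, 50 °C) to give methyl 2-hydroxy-6-[2-(4-hydroxyphenyl)ethyl]-3-(3-methylbut-2-en-1-yl)-4-[(2-methylbut-3-yn-2-yl)oxy]benzoate F4. Heating F4 in xylene at 140 °C should bring about the propargyl Claisen rearrangement to C5 (the only free ortho position, since C3 is blocked), enolisation, and a 1,5-hydrogen shift to the same ortho-quinone methide 13, which closes as in step 6. The fallback comes back to the route at 14.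

**Step 1.** The amide enolate may acylate itself on unreacted Weinreb amide, or be alkylated twice, before the bromide is consumed. The fallback makes the same C–C bond with a stabilised malonate anion. It sets out from 2 and 8. Alkylation (NaH, THF, 0 °C → rt) gives dimethyl 2-(3-methylbut-2-en-1-yl)propanedioate F5. Krapcho demethoxycarbonylation (LiCl, wet DMSO, 150 °C) gives methyl 5-methylhex-4-enoate F6. Amidation with N,O-dimethylhydroxylamine hydrochloride and i-PrMgCl (THF, −20 °C) gives the Weinreb amide. The fallback comes back to the route at 3.

## Further compounds

F1 | step 5 | (3Z)-1-{4-[(tert-butyldimethylsilyl)oxy]phenyl}-9-methyldeca-3,8-dien-5-one | CC(C)=CCCC(=O)/C=C\CCc1ccc(O[Si](C)(C)C(C)(C)C)cc1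
F2 | step 5 | methyl (1RS,6SR)-4-hydroxy-6-[2-(4-hydroxyphenyl)ethyl]-3-(3-methylbut-2-en-1-yl)-2-oxocyclohex-3-ene-1-carboxylate (racemic, trans; one enol form of the 2,4-dione) | COC(=O)[C@H]1C(=O)C(CC=C(C)C)=C(O)C[C@@H]1CCc1ccc(O)cc1
F3 | step 5 | methyl 4-hydroxy-6-[2-(4-hydroxyphenyl)ethyl]-3-(3-methylbut-2-en-1-yl)-2-oxo-1-(phenylselanyl)cyclohex-3-ene-1-carboxylate (racemic; selanyl group trans to the C6 side chain) | COC(=O)[C@]1([Se]c2ccccc2)C(=O)C(CC=C(C)C)=C(O)C[C@@H]1CCc1ccc(O)cc1
F4 | step 6 | methyl 2-hydroxy-6-[2-(4-hydroxyphenyl)ethyl]-3-(3-methylbut-2-en-1-yl)-4-[(2-methylbut-3-yn-2-yl)oxy]benzoate | COC(=O)c1c(O)c(CC=C(C)C)c(OC(C)(C)C#C)cc1CCc1ccc(O)cc1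
F5 | step 1 | dimethyl 2-(3-methylbut-2-en-1-yl)propanedioate | COC(=O)C(CC=C(C)C)C(=O)OC
F6 | step 1 | methyl 5-methylhex-4-enoate | COC(=O)CCC=C(C)C
A1 | alternative 1 | methyl 2,4-dihydroxy-6-[2-(4-hydroxyphenyl)ethyl]benzoate | COC(=O)c1c(O)cc(O)cc1CCc1ccc(O)cc1
A2 | alternative 2 | methyl 2,4-dihydroxy-6-[2-(4-hydroxyphenyl)ethyl]-3,5-bis(3-methylbut-2-en-1-yl)benzoate | COC(=O)c1c(O)c(CC=C(C)C)c(O)c(CC=C(C)C)c1CCc1ccc(O)cc1
A3 | alternative 3 | {[1-methoxy-2-(3-methylbut-2-en-1-yl)buta-1,3-diene-1,3-diyl]bis(oxy)}bis(trimethylsilane) (geometry at C1=C2 not defined) | COC(O[Si](C)(C)C)=C(CC=C(C)C)C(=C)O[Si](C)(C)C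
A4 | alternative 3 | methyl 5-{4-[(tert-butyldimethylsilyl)oxy]phenyl}pent-2-ynoate | COC(=O)C#CCCc1ccc(O[Si](C)(C)C(C)(C)C)cc1
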